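Start at the late end of the runs. At 25.0 min the left-handed substrate reads 0.8% in the dusk run and 1.5% in the dawn run, after a string of zeros. With a scatter of 1 percentage point, you cannot read a return from those two points.

common to all: gas 29 mM (held)
- dusk: left-handed substrate 0.034 M; right-handed substrate 0.034 M; run made earlier
- dawn: left-handed substrate 0.075 M; right-handed substrate 0.075 M; run made earlier
- flask: left-handed substrate 0.050 M; right-handed substrate 0.050 M; time 20 min

| run | time / min | right-handed substrate / % | left-handed substrate / % |
|---|---|---|---|
| dusk | 2.00 | 48.8 | 22.2 |
| dusk | 3.00 | 48.2 | 15.1 |
| dusk | 5.00 | 48.4 | 3.9 |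
| dusk | 8.00 | 48.5 | 0.4 |
| dusk | 15.0 | 43.8 | 0 |
| dusk | 25.0 | 39.6 | 0.8 |
| dawn | 4.00 | 49.4 | 12.6 |
| dawn | 8.00 | 47.5 | 2.2 |
| dawn | 12.0 | 46.3 | 0 |
| dawn | 15.0 | 44.4 | 0 |
| dawn | 20.0 | 43.0 | 0 |
| dawn | 25.0 | 39.5 | 1.5 |

(each reading ± 1 percentage point)

1. whether the excess of right-handed substrate over left-handed substrate among what is left of the two reaches 98% by 20 min (yes / no)
2. the highest excess of right-handed substrate over left-handed substrate among what is left of the two up to 20 min

- partner is single-handed; left-handed substrate and right-handed substrate are mirror images of each other, charged as a racemate, each of them at the stated concentration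
- at the start none of the gas is in solution
- the handed part of partner does not stay in what it makes, so the products of the two hands are mirror images too

The next flask hangs on one level. Take right-handed substrate near 47.5%, as in the dawn run at 8.00 min. The ceiling is then 0.480%: the left-handed level at which the excess equals the wanted one, found as the right-handed level times the ratio of one minus the excess to one plus the excess. It lies below one standard deviation, so you extrapolate to it.

Two readings of left-handed substrate give a log slope of 0.580 min⁻¹ in the dusk run, from 2.00 min to 5.00 min, and 0.436 min⁻¹ in the dawn run, from 4.00 min to 8.00 min. These are rough readings over different times, and the dawn slope rests on a scattered 2.2%, so do not compare the two charges by them. Carry each slope on from its last clear reading down to the ceiling. As an estimate, that gives 8.61 min and 11.5 min. The flask's charge lies between the two, and both times are earlier than 20 min. So my reckoning says yes. Leave the charge and the held gas as they are, and stop the flask at 11.5 min, because right-handed substrate keeps falling: the dawn run goes on to 43.0% at 20.0 min.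

The forecast differs. It says no, with a top of 97.5%, holding that “both hands share one equilibrium” and that left-handed substrate bottoms near 0.5%.

The flask gives yes, with a top of >99.9%.

    partner + left-handed substrate → left-handed product (k = 0.480 L mol⁻¹ s⁻¹)
    partner + right-handed substrate → right-handed product (k = 0.00640 L mol⁻¹ s⁻¹)
    left-handed product ⇌ right-handed product (k = 0.0190 s⁻¹)
    gas ⇌ partner, rate k4*(csat - [partner]) (kL = 0.0220 s⁻¹)
    partner → decomposed reagent (k = 0.00440 s⁻¹)

In the flask the excess reaches 98% at 8.68 min, before the later of your two times, and left-handed substrate stands at 0.193% at 10.0 min, under the ceiling. At 6.01 min partner has a half-life of 2.6 min by decomposition against 8.6 min by left-handed substrate, so decomposition uses it 3.3 times as fast, and partner stands at 0.0239 M at 20.0 min.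

(All runs are simulated for substances that don't exist.)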